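**Plan**

1. Retrosynthesis: ring D (the 2,2-dimethyl-2H-pyran fused at C2'–C3' of ring B) is opened first at O–CMe2. The array O–C2'=C3'–CH=CH–CMe2 is the closed valence isomer of an ortho-quinone methide (a 1-oxatriene), so a retro-oxa-6π cut plus the C3'–CH cut leads to a ring-B phenol (free O2'–H, free C3'–H, C1' blocked) and 3-methylbut-2-enal.
2. Next cuts: the C3–H/C4–H bonds (asymmetric hydrogenation of the isoflav-3-ene C3=C4), then O1–C2 (Mitsunobu) and the C2 oxidation level (coumarin lactone), and last C3=C4 together with the lactone C–O, which give a ring-A salicylaldehyde and a ring-B benzofuran-2(3H)-one.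
3. Forward: ring C arises first as a coumarin by Knoevenagel condensation and translactonisation, which frees only O2' of ring B. It is reduced, closed again as a 2H-chromene and hydrogenated; ring D is annulated last.
4. Stereochemistry: the single stereocentre C3 (R) comes from catalyst-controlled iridium hydrogenation and cannot enolise afterwards. Helpers: MOM on O7 and O4' throughout, benzyl on O2' from step 4 to step 8.

Key step: step 9

Remark: the sense of induction of the iridium P,N catalyst on this 3-aryl-2H-chromene is assumed to be settled by a small trial; the (S)-ligand is written, and its antipode serves if the trial points to the 3S series.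

**Route**

Step 1
Reactants: 1 2,4-dihydroxy-6-methoxybenzaldehyde
Product: 2 2-hydroxy-6-methoxy-4-(methoxymethoxy)benzaldehyde
Conditions: MOMCl (1.1 equiv), iPr2NEt, CH2Cl2, 0 °C to rt
Reagents that add atoms: chloromethyl methyl ether, COCCl
Why: Chemoselective Williamson-type O-alkylation, in which the 2-OH is held in a hydrogen bond to the formyl group and only the para 4-OH is etherified, fixing which ring-A oxygen ends as O7.

Step 2
Reactants: 3 6-hydroxybenzofuran-2(3H)-one
Product: 4 6-(methoxymethoxy)benzofuran-2(3H)-one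
Conditions: MOMCl (1.05 equiv), iPr2NEt, CH2Cl2, 0 °C
Reagents that add atoms: chloromethyl methyl ether, COCCl
Why: Phenol O-alkylation with a weak amine base in the cold, where the free phenol should react faster than the lactone enolate, while the lactone keeps the future O2' masked so the two ring-B oxygens are differentiated from the start.

Step 3
Reactants: 2 2-hydroxy-6-methoxy-4-(methoxymethoxy)benzaldehyde, 4 6-(methoxymethoxy)benzofuran-2(3H)-one
Product: 6 3-[2-hydroxy-4-(methoxymethoxy)phenyl]-5-methoxy-7-(methoxymethoxy)-2H-chromen-2-one, via benzylidene lactone 5 (not isolated)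
Conditions: Et3N (2 equiv), toluene, 100 °C
Reagents that add atoms: none
Why: Knoevenagel condensation of the acidic C3 methylene of the benzofuranone with the aldehyde gives benzylidene lactone 5, whose ring-A ortho-phenoxide then transacylates the aryl ester (translactonisation) to the conjugated six-membered coumarin, a known way to 3-(2-hydroxyaryl)coumarins that releases only the O2' phenol of ring B.

Step 4
Reactants: 6 3-[2-hydroxy-4-(methoxymethoxy)phenyl]-5-methoxy-7-(methoxymethoxy)-2H-chromen-2-one
Product: 7 3-[2-(benzyloxy)-4-(methoxymethoxy)phenyl]-5-methoxy-7-(methoxymethoxy)-2H-chromen-2-one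
Conditions: BnBr, K2CO3, DMF, rt
Reagents that add atoms: benzyl bromide, BrCc1ccccc1
Why: Williamson etherification of the single free phenol, so that O2' cannot compete with the ring-A phenol in the ring closure of step 6 or bind the catalyst in step 7.

Step 5
Reactants: 7 3-[2-(benzyloxy)-4-(methoxymethoxy)phenyl]-5-methoxy-7-(methoxymethoxy)-2H-chromen-2-one
Product: 8 (Z)-2-[2-(benzyloxy)-4-(methoxymethoxy)phenyl]-3-[2-hydroxy-6-methoxy-4-(methoxymethoxy)phenyl]prop-2-en-1-ol
Conditions: iBu2AlH (4 equiv), CH2Cl2, −78 to 0 °C; aq. potassium sodium tartrate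
Reagents that add atoms: none
Why: 1,2-Reduction of the unsaturated lactone by the aluminium hydride through the lactol and enal to the allylic alcohol, with the Z geometry inherited from the ring and the MOM and benzyl ethers inert to hydride.

Step 6
Reactants: 8 (Z)-2-[2-(benzyloxy)-4-(methoxymethoxy)phenyl]-3-[2-hydroxy-6-methoxy-4-(methoxymethoxy)phenyl]prop-2-en-1-ol
Product: 9 3-[2-(benzyloxy)-4-(methoxymethoxy)phenyl]-5-methoxy-7-(methoxymethoxy)-2H-chromene
Conditions: PPh3, DIAD, THF, 0 °C to rt
Reagents that add atoms: none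
Why: Intramolecular Mitsunobu etherification, in which the ring-A phenol displaces the activated primary allylic alcohol in a 6-exo-tet closure pre-organised by the Z alkene, giving the isoflav-3-ene without acid that would endanger the MOM groups.

Step 7
Reactants: 9 3-[2-(benzyloxy)-4-(methoxymethoxy)phenyl]-5-methoxy-7-(methoxymethoxy)-2H-chromene
Product: 10 (3R)-3-[2-(benzyloxy)-4-(methoxymethoxy)phenyl]-5-methoxy-7-(methoxymethoxy)chromane
Conditions: H2 (50 bar), [Ir(cod)((S)-tBu-PHOX)]BArF (2 mol %; BArF = B[3,5-(CF3)2C6H3]4), CH2Cl2, rt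
Reagents that add atoms: none
Why: Iridium-catalysed asymmetric hydrogenation of a non-functionalised trisubstituted aryl alkene, a reaction type known for 3-aryl-2H-chromenes, in which the chiral P,N ligand pocket distinguishes the enantiotopic faces of C3=C4 and syn delivery of H2 creates C3, to be R with the ligand antipode chosen as in the remark.

Step 8
Reactants: 10 (3R)-3-[2-(benzyloxy)-4-(methoxymethoxy)phenyl]-5-methoxy-7-(methoxymethoxy)chromane
Product: 11 2-[(3R)-5-methoxy-7-(methoxymethoxy)chroman-3-yl]-5-(methoxymethoxy)phenol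
Conditions: H2 (1 atm), Pd/C (10 wt %), EtOAc–EtOH, rt
Reagents that add atoms: none
Why: Heterogeneous hydrogenolysis of the benzyl aryl ether releases the O2' phenol alone, while the MOM ethers, the aryl methyl ether, the non-benzylic chroman C–O bond and C3 are unaffected.

Step 9
Reactants: 11 2-[(3R)-5-methoxy-7-(methoxymethoxy)chroman-3-yl]-5-(methoxymethoxy)phenol
Product: 14 (3R)-5-methoxy-7-(methoxymethoxy)-3-[5-(methoxymethoxy)-2,2-dimethyl-2H-chromen-8-yl]chromane, via benzodioxaborin 12 (not isolated), via ortho-quinone methide 13 (not isolated)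
Conditions: 3-methylbut-2-enal (2 equiv), PhB(OH)2 (1 equiv), EtCO2H (0.3 equiv), toluene, reflux with azeotropic removal of water
Reagents that add atoms: 3-methylbut-2-enal, CC(C)=CC=O
Why: PhB(OH)2 condenses with the O2' hydroxyl of ring B and holds the aldehyde in a six-membered boron chelate, so that the formyl carbon bonds to the only free ortho carbon, C3', and the adduct is trapped as benzodioxaborin 12; at reflux 12 extrudes the boron unit to give ortho-quinone methide 13, the 1-oxatriene O=C2'–C3'=CH–CH=CMe2, which closes by a thermal disrotatory oxa-6π electrocyclisation that forms the O–CMe2 bond and restores the aromaticity of ring B. The closest known reaction type is the arylboronic acid-templated ortho-condensation of phenols with α,β-unsaturated aldehydes to 2H-chromenes, a formal [3+3] annulation (Knoevenagel-type C-alkylation, then electrocyclisation). Ring D is closed in a pericyclic 6π mode (six-membered, endo with respect to both new double bonds) and not by ionic substitution at the tertiary carbon. No stereocentre is created, since CMe2 carries two methyl groups, and the existing C3 (R) lies outside the reacting array and cannot enolise or ionise. The step needs regioselectivity for C3' and O2' over C5' and O4' and chemoselectivity against the electron-rich ring A: C1' is blocked by the chroman, O4' and O7 are MOM ethers so that only O2' can bind boron and become the dienone oxygen, and ring A offers no free hydroxyl for templated attack.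

Step 10
Reactants: 14 (3R)-5-methoxy-7-(methoxymethoxy)-3-[5-(methoxymethoxy)-2,2-dimethyl-2H-chromen-8-yl]chromane
Product: 15 (3R)-3-(5-hydroxy-2,2-dimethyl-2H-chromen-8-yl)-5-methoxychroman-7-ol
Conditions: HCl (3 M aq., 5 equiv), MeOH, 40 °C
Reagents that add atoms: none
Why: Acid-catalysed acetal exchange (solvolysis of both MOM ethers by methanol) under mild conditions should leave the aryl methyl ether, the 2,2-dimethylchromene and the non-epimerisable C3 untouched.

**Compound list**

1 | 2,4-dihydroxy-6-methoxybenzaldehyde | COc1cc(O)cc(O)c1C=O | starting material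
2 | 2-hydroxy-6-methoxy-4-(methoxymethoxy)benzaldehyde | COCOc1cc(O)c(C=O)c(OC)c1 | intermediate
3 | 6-hydroxybenzofuran-2(3H)-one | O=C1Cc2ccc(O)cc2O1 | starting material
4 | 6-(methoxymethoxy)benzofuran-2(3H)-one | COCOc1ccc2c(c1)OC(=O)C2 | intermediate
5 | (Z)-3-[2-hydroxy-6-methoxy-4-(methoxymethoxy)benzylidene]-6-(methoxymethoxy)benzofuran-2(3H)-one | O=C1Oc2cc(OCOC)ccc2/C1=C/c1c(O)cc(OCOC)cc1OC | intermediate (not isolated)
6 | 3-[2-hydroxy-4-(methoxymethoxy)phenyl]-5-methoxy-7-(methoxymethoxy)-2H-chromen-2-one | O=C1Oc2cc(OCOC)cc(OC)c2C=C1c1ccc(OCOC)cc1O | intermediate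
7 | 3-[2-(benzyloxy)-4-(methoxymethoxy)phenyl]-5-methoxy-7-(methoxymethoxy)-2H-chromen-2-one | O=C1Oc2cc(OCOC)cc(OC)c2C=C1c1ccc(OCOC)cc1OCc1ccccc1 | intermediate
8 | (Z)-2-[2-(benzyloxy)-4-(methoxymethoxy)phenyl]-3-[2-hydroxy-6-methoxy-4-(methoxymethoxy)phenyl]prop-2-en-1-ol | OC/C(c1ccc(OCOC)cc1OCc1ccccc1)=C\c1c(O)cc(OCOC)cc1OC | intermediate
9 | 3-[2-(benzyloxy)-4-(methoxymethoxy)phenyl]-5-methoxy-7-(methoxymethoxy)-2H-chromene | COc1cc(OCOC)cc2c1C=C(c1ccc(OCOC)cc1OCc1ccccc1)CO2 | intermediate
10 | (3R)-3-[2-(benzyloxy)-4-(methoxymethoxy)phenyl]-5-methoxy-7-(methoxymethoxy)chromane | COc1cc(OCOC)cc2c1C[C@H](c1ccc(OCOC)cc1OCc1ccccc1)CO2 | intermediate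
11 | 2-[(3R)-5-methoxy-7-(methoxymethoxy)chroman-3-yl]-5-(methoxymethoxy)phenol | COc1cc(OCOC)cc2c1C[C@H](c1ccc(OCOC)cc1O)CO2 | intermediate
12 | 8-[(3R)-5-methoxy-7-(methoxymethoxy)chroman-3-yl]-5-(methoxymethoxy)-4-(2-methylprop-1-en-1-yl)-2-phenyl-4H-1,3,2-benzodioxaborinine (both epimers at C4 of the boron ring) | COc1cc(OCOC)cc2c1C[C@H](c1ccc(OCOC)c3c1OB(c1ccccc1)OC3C=C(C)C)CO2 | intermediate (not isolated)
13 | (6Z)-2-[(3R)-5-methoxy-7-(methoxymethoxy)chroman-3-yl]-5-(methoxymethoxy)-6-(3-methylbut-2-en-1-ylidene)cyclohexa-2,4-dien-1-one | COc1cc(OCOC)cc2c1C[C@H](C1=CC=C(OCOC)/C(=C/C=C(C)C)C1=O)CO2 | intermediate (not isolated)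
14 | (3R)-5-methoxy-7-(methoxymethoxy)-3-[5-(methoxymethoxy)-2,2-dimethyl-2H-chromen-8-yl]chromane | COc1cc(OCOC)cc2c1C[C@H](c1ccc(OCOC)c3c1OC(C)(C)C=C3)CO2 | intermediate
15 | (3R)-3-(5-hydroxy-2,2-dimethyl-2H-chromen-8-yl)-5-methoxychroman-7-ol | COc1cc(O)cc2c1C[C@H](c1ccc(O)c3c1OC(C)(C)C=C3)CO2 | target

**Count**

Total steps: 10. Longest linear sequence: 9 steps (3 → 4 → 6 → 7 → 8 → 9 → 10 → 11 → 14 → 15; the branch from 1 is equally long).

**Steps most likely to fail, with fallbacks**

Step 7. The hindered trisubstituted alkene, flanked by the ortho-benzyloxy ring B, may be reduced slowly or with poor facial discrimination, and the acidic iridium hydrides may strip MOM groups. Fallback: from 9, unselective hydrogenation with concurrent O-debenzylation (H2, Pd/C, EtOAc–EtOH) should give racemic 2-[5-methoxy-7-(methoxymethoxy)chroman-3-yl]-5-(methoxymethoxy)phenol F1. This is resolved by preparative chromatography on a chiral stationary phase (amylose or cellulose carbamate type). The 3R enantiomer is compound 11, where the route is rejoined; steps 7 and 8 are bypassed.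

Step 9. C-alkylation at the crowded C3' between two oxygen substituents may be incomplete, the aldehyde may attack the electron-rich ring A instead, or the MOM ethers may be lost under acid at reflux. Fallback: from 11, O-alkylation with 3-chloro-3-methylbut-1-yne (DBU, CuCl2 cat., MeCN, 0 °C) should give (3R)-5-methoxy-7-(methoxymethoxy)-3-[4-(methoxymethoxy)-2-(2-methylbut-3-yn-2-yloxy)phenyl]chromane F2. Heating in PhNEt2 at 190 °C should then bring about an aromatic propargyl Claisen rearrangement to C3', the only free ortho position, and enolisation to 2-[(3R)-5-methoxy-7-(methoxymethoxy)chroman-3-yl]-5-(methoxymethoxy)-6-(3-methylbuta-1,2-dien-1-yl)phenol F3. A [1,5]-hydrogen shift in F3 gives the same ortho-quinone methide 13, which electrocyclises to 14, where the route is rejoined.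

Step 3. Knoevenagel addition to the electron-rich, doubly ortho-substituted aldehyde may be sluggish, the lactone enolate may self-condense, or the benzylidene lactone may stall in the geometry that cannot transacylate. Fallback: from 4, methanolysis (K2CO3, MeOH, 0 °C) should give methyl [2-hydroxy-4-(methoxymethoxy)phenyl]acetate F4. Benzylation (BnBr, K2CO3, DMF) gives methyl [2-(benzyloxy)-4-(methoxymethoxy)phenyl]acetate F5, and saponification (LiOH, THF–H2O) gives [2-(benzyloxy)-4-(methoxymethoxy)phenyl]acetic acid F6. Perkin–Oglialoro condensation of F6 with aldehyde 2 (Ac2O, Et3N, 110 °C) should give coumarin 7 directly, where the route is rejoined; steps 3 and 4 are bypassed.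

**Further compounds**

F1 | step 7 | racemic 2-[5-methoxy-7-(methoxymethoxy)chroman-3-yl]-5-(methoxymethoxy)phenol | COc1cc(OCOC)cc2c1CC(c1ccc(OCOC)cc1O)CO2
F2 | step 9 | (3R)-5-methoxy-7-(methoxymethoxy)-3-[4-(methoxymethoxy)-2-(2-methylbut-3-yn-2-yloxy)phenyl]chromane | COc1cc(OCOC)cc2c1C[C@H](c1ccc(OCOC)cc1OC(C)(C)C#C)CO2
F3 | step 9 | 2-[(3R)-5-methoxy-7-(methoxymethoxy)chroman-3-yl]-5-(methoxymethoxy)-6-(3-methylbuta-1,2-dien-1-yl)phenol | COc1cc(OCOC)cc2c1C[C@H](c1ccc(OCOC)c(C=C=C(C)C)c1O)CO2
F4 | step 3 | methyl [2-hydroxy-4-(methoxymethoxy)phenyl]acetate | COC(=O)Cc1ccc(OCOC)cc1O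
F5 | step 3 | methyl [2-(benzyloxy)-4-(methoxymethoxy)phenyl]acetate | COC(=O)Cc1ccc(OCOC)cc1OCc1ccccc1
F6 | step 3 | [2-(benzyloxy)-4-(methoxymethoxy)phenyl]acetic acid | OC(=O)Cc1ccc(OCOC)cc1OCc1ccccc1
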